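The earlier runs and the new flask stem from a simulated flask with made-up constants; scatter was added.

Divide the nucleophile charged by the electrophile lost at 15 h, run by run.

| setting | north-west | south | east | flask |
|---|---|---|---|---|
| electrophile | 0.25 M | 0.38 M | 0.50 M | 0.50 M |
| nucleophile | 0.55 M | 0.55 M | 0.83 M | 0.550 M |
| remark | run made earlier | run made earlier | run made earlier |  |
| time |  |  |  | 15 h |

- north-west (time / h: electrophile / %, target / %): 1.00: 91, 9; 3.00: 67, 9; 5.00: 59, 14; 8.00: 47, 9; 12.0: 37, 6; 15.0: 33, 7
- south (time / h: electrophile / %, target / %): 1.33: 84, 9; 2.00: 82, 11; 3.00: 69, 12; 5.00: 64, 6; 10.0: 53, 11; 15.0: 51, 6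
- east (time / h: electrophile / %, target / %): 1.33: 73, 10; 4.00: 57, 11; 8.00: 50, 7; 10.0: 49, 9; 15.0: 44, 7

(each reading ± 2 percentage points)

- the earlier runs do not show how much of nucleophile is bound; that part of a forecast is a guess

- part of the electrophile that has reacted at 15 h
- share of the unused nucleophile that is free and not bound as protonated nucleophile, at 15 h

What do the readings show first? The north-west and south runs share one [nucleophile]. They lost 0.167 M and 0.186 M of electrophile, though the south run charged more. The charge of electrophile rose by a factor of 1.52, the loss by a factor of 1.11.

What do you carry over? The price: nucleophile charged per electrophile lost by 15 h. The runs read 3.28, 2.95 and 2.96, with a mean of 3.07.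

But the readings still drift at the end. Is that a stall? I don't claim one. The price is a ratio at one time, and the flask is asked at that same time.

Your number for the flask? Its [nucleophile] divided by the price and by its [electrophile] gives 35.9% reacted.

And the free share? The runs don't show it. If the price measures nucleophile really spent, I guess the free share low, and it stays a guess.

The forecast says 40% (35% to 46%), above my figure. For the free share it says 45% (22% to 72%). It writes of the runs that their loss “suggests that acid released by the reaction ties up a second nucleophile”.

The flask gives 40.6% reacted and a free share of 7.07%, so the forecast is right on the first and 38 percentage points too high on the second.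

electrophile + nucleophile → acid set free + target (k = 0.293 L mol⁻¹ h⁻¹); nucleophile + acid set free ⇌ protonated nucleophile, settled at all times (K = 656 L mol⁻¹); nucleophile + target → over-reaction product (k = 1.85 L mol⁻¹ h⁻¹) The flask's price is 2.71. The nucleophile is the limiting reagent: 2.5% of its charge stands unbound at 15.0 h, against 59% of the electrophile. The half-life of electrophile by its first step grows from 7.9 h at 1.87 h to 170 h at 15.0 h, long against the 15 h of the run. The neighbour flask with 1.4 M of nucleophile, priced at the mean, should reach 91.3%; it reaches 84.2%, a price of 3.32.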